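## Retrosynthetic overview

1. Feature, in drimane numbering (ring A C1–C5/C10, ring B C5–C10, C11 = OCH2 on C9, C12 = CH2 on C8): ring A without C2 is a 2-methylcyclopent-2-enone (C3=O, C4–CH3, C4=C5, C10, C1) fused to ring B at C5–C10. That unit is the carbonylative [2+2+1] adduct of a 1,7-enyne.
2. Endgame disconnections: C11–O(aryl) by Mitsunobu reaction with umbelliferone, C8=C12 by methylenation of a C6=C7 enone, C3–OH by hydride, and the second C4 methyl plus H5 by reductive methylation of the 4-methyl-4-en-3-one.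
3. Key disconnection: C1–C2 and C2–C3. The 4-methyl-1,4-dien-3-one gives up C2 and goes back to the 3-silyloxy cyclopentadiene of the five-membered enone (forward: cyclopropanation, FeCl3 fragmentation, loss of HCl).
4. Enyne: an Evans syn aldol of the 3-methylbut-3-enoyl imide with hex-4-ynal sets C9. C8 is carried as a temporary carbinol tied to O11 in an acetonide, which avoids an epimerisable β,γ-unsaturated ketone and supplies the chair that relays C9 to C10.
5. Ring order: dioxane (temporary), then ring B and the five-membered ring together (Pauson–Khand), then six-membered ring A by enlargement. The coumarin is bought.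

Key step: step 8

Assumption: the target is taken as drawn, (3R,5S,9R,10R). This is the antipodal drimane series with equatorial 3-OH, trans ring fusion and equatorial C9 side chain. Drimane numbering is applied to every intermediate. TBS = tert-butyldimethylsilyl, PPTS = pyridinium p-toluenesulfonate, DIAD = diisopropyl azodicarboxylate.

## Route

Step 1
Reactants: 1 hex-4-yn-1-ol
Product: 2 hex-4-ynal
Conditions: TEMPO (10 mol %), PhI(OAc)2 (1.1 equiv), CH2Cl2, rt
Reagents that add atoms: none
Why: Oxoammonium-catalysed alcohol oxidation (TEMPO/PhI(OAc)2) stops at the aldehyde and leaves the internal alkyne untouched.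

Step 2
Reactants: 3 3-methylbut-3-enoic acid; 4 (S)-4-benzyl-1,3-oxazolidin-2-one
Product: 6 (S)-4-benzyl-3-(3-methylbut-3-enoyl)-1,3-oxazolidin-2-one, via mixed pivalic anhydride 5 (not isolated)
Conditions: t-BuCOCl, Et3N, THF, −20 °C; then LiCl, 4, −20 °C → rt
Reagents that add atoms: none
Why: N-acylation of the oxazolidinone through a mixed anhydride needs no strong base, so the β,γ-alkene should stay in place, and any conjugated isomer would give the same dienolate in step 3.

Step 3
Reactants: 6 N-acyl oxazolidinone; 2 hex-4-ynal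
Product: 9 (S)-4-benzyl-3-[(2S,3R)-3-hydroxy-2-(prop-1-en-2-yl)oct-6-ynoyl]-1,3-oxazolidin-2-one, via boron dienolate 7 (not isolated), via boron aldolate 8 (not isolated)
Conditions: n-Bu2BOTf, Et3N, CH2Cl2, −78 → 0 °C; 2, −78 → 0 °C; then pH 7 buffer, MeOH, 30% H2O2, 0 °C
Reagents that add atoms: none
Why: Evans syn aldol reaction, in which the (Z)-boron dienolate reacts at its α-carbon C9 through a Zimmerman–Traxler chair on the face away from the benzyl group, setting C9 (S here, R from step 4 on by a priority change only) and the temporary C8 carbinol (R) in a syn relation.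

Step 4
Reactants: 9 aldol adduct
Product: 10 (2R,3R)-2-(prop-1-en-2-yl)oct-6-yne-1,3-diol
Conditions: LiBH4, Et2O–THF, 0 °C
Reagents that add atoms: none
Why: Reductive cleavage of the imide turns the acyl carbon into C11H2OH without touching C9, the alkene or the alkyne, and returns the auxiliary.

Step 5
Reactants: 10 diol
Product: 11 (4R,5R)-2,2-dimethyl-4-(pent-3-yn-1-yl)-5-(prop-1-en-2-yl)-1,3-dioxane
Conditions: Me2C(OMe)2, PPTS (cat.), CH2Cl2, rt
Reagents that add atoms: 2,2-dimethoxypropane, COC(C)(C)OC
Why: Acid-catalysed transketalisation gives the 4,5-cis acetonide, whose chair holds the C8 chain equatorial and the isopropenyl group axial because the other chair would put C7 syn-axial to an acetonide methyl.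

Step 6
Reactants: 11 acetonide enyne
Product: 13 ring A-nor enone (8R,9R,10S), via alkyne-Co2(CO)6 complex 12 (not isolated)
Conditions: Co2(CO)8 (1.1 equiv), ClCH2CH2Cl, rt; then n-BuSMe (3.5 equiv), 83 °C
Reagents that add atoms: dicobalt octacarbonyl Co2(CO)8 (one CO becomes C3=O), [Co].[Co].[C-]#[O+].[C-]#[O+].[C-]#[O+].[C-]#[O+].[C-]#[O+].[C-]#[O+].[C-]#[O+].[C-]#[O+]
Why: Intramolecular Pauson–Khand reaction of a 1,7-enyne, in which the locked dioxane chair makes ring B close through a chair with C11 equatorial, the five-membered metallacycle keeps C1 in the plane of the nascent C4=C5 bond, and the C10 methyl is therefore axial and cis to C11 (10S).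

Step 7
Reactants: 13 ring A-nor enone
Product: 15 silyl dienol ether (8R,9R,10R), via lithium dienolate 14 (not isolated)
Conditions: LiN(iPr)2, THF, −78 °C; Me3SiCl, −78 → 0 °C; cold aq NaHCO3/pentane work-up
Reagents that add atoms: chlorotrimethylsilane, C[Si](C)(C)Cl
Why: Kinetic α′-deprotonation of the cyclopentenone at C1H2 rather than at γ-C6H2, followed by O-silylation, gives the cross-conjugated 3-silyloxy cyclopentadiene.

Step 8
Reactants: 15 silyl dienol ether
Product: 18 4-methyl-1,4-dien-3-one (8R,9R,10S), via silyloxycyclopropane 16 (not isolated), via 1-chloro enone 17 (not isolated)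
Conditions: Et2Zn (1.5 equiv), CH2I2 (1.5 equiv), Et2O, 0 °C → rt, aq NH4Cl wash, crude; FeCl3 (2.5 equiv), DMF, 0 °C → rt, crude; NaOAc, MeOH, reflux
Reagents that add atoms: diiodomethane, ICI
Why: Saegusa–Ito one-carbon ring enlargement (Furukawa-type Simmons–Smith cyclopropanation, oxidative cyclopropane fragmentation, dehydrochlorination), the closest known case being its use on cross-conjugated silyl dienol ethers of cyclic enones. EtZnCH2I delivers C2 concertedly to C1=C3, which forms C1–C2 and C2–C3 and closes a three-membered ring by [2+1] addition; the transient centres C1 and C3 of 16 follow approach on the face of the C10 methyl, away from C9, and both are erased again, so no lasting stereocentre is created. FeCl3 exchanges silicon for iron at O3 and trivalent iron takes one electron, and the oxygen-centred radical breaks the shared C1–C3 bond because that releases cyclopropane strain, gives the secondary C1 radical rather than a primary one and leaves the C3 ketone conjugated with C4=C5; six-membered ring A is thus closed not by a new cyclisation but by merging the three- and five-membered rings. A second FeCl3 transfers chlorine to C1 to give 17, and NaOAc removes HCl by E1cB (C2–H, C1–Cl) to give the C1=C2 bond of 18. The step needs site selectivity between the two double bonds of the diene, and the substrate secures it: C1=C3 carries the oxygen donor and a hydrogen, whereas C4=C5 is tetrasubstituted, receives no push from O3 and is shielded by C10 and ring B, and the carbenoid is kept to a small excess. The place of insertion was fixed by the kinetic deprotonation at C1 in step 7, quaternary C10 rules out 1,5-hydrogen shifts of the cyclopentadiene, and FeCl3 tamed by DMF at 0 °C should spare the acetonide.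

Step 9
Reactants: 18 4-methyl-1,4-dien-3-one
Product: 19 4-methyl-4-en-3-one (8R,9R,10S)
Conditions: H2 (1 atm), RhCl(PPh3)3 (10 mol %), benzene–EtOH, rt
Reagents that add atoms: none
Why: Homogeneous hydrogenation with RhCl(PPh3)3 saturates the disubstituted C1=C2 bond of a 1,4-dien-3-one and cannot bind the tetrasubstituted C4=C5 bond, as known for santonin-type and steroidal dienones.

Step 10
Reactants: 19 4-methyl-4-en-3-one
Product: 21 (5S,8R,9R,10R)-8,11-(isopropylidenedioxy)-12-nordriman-3-one, via lithium enolate 20 (not isolated)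
Conditions: Li (2.2 equiv), NH3(l)–THF, t-BuOH (1.0 equiv), −78 → −33 °C; then MeI, −78 °C → rt
Reagents that add atoms: iodomethane, CI
Why: Dissolving-metal reductive alkylation, in which C5 of the reduced enone is protonated axially and anti to the C10 methyl, setting the trans ring fusion (5S), and the regiodefined C3–C4 enolate 20 is then C-methylated at C4.

Step 11
Reactants: 21 3-ketone
Product: 22 (3R,5S,8R,9R,10R)-8,11-(isopropylidenedioxy)-12-nordriman-3-ol
Conditions: NaBH4, MeOH, 0 °C
Reagents that add atoms: none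
Why: Hydride reduction of a 4,4-dimethyl-3-ketone in a trans-decalin, where NaBH4 attacks axially from the face opposite the axial C4 and C10 methyls and gives the equatorial alcohol cis to the C10 methyl (3R).

Step 12
Reactants: 22 3-alcohol
Product: 23 3-O-TBS ether of 22
Conditions: TBSOTf, 2,6-lutidine, CH2Cl2, −78 → 0 °C
Reagents that add atoms: tert-butyldimethylsilyl triflate, CC(C)(C)[Si](C)(C)OS(=O)(=O)C(F)(F)F
Why: Silylation with the silyl triflate overcomes the hindrance of the C3–OH next to quaternary C4 and masks it against LiN(iPr)2 and Cp2TiMe2 in later steps.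

Step 13
Reactants: 23 acetonide silyl ether
Product: 24 (3R,5S,8R,9R,10R)-3-(TBS-oxy)-12-nordrimane-8,11-diol
Conditions: PPTS (cat.), MeOH, rt
Reagents that add atoms: none
Why: Mild acid-catalysed transketalisation to methanol removes the strained acetonide, while the hindered secondary silyl ether at C3 is inert to PPTS.

Step 14
Reactants: 24 8,11-diol
Product: 25 (3R,5S,8R,9R,10R)-3,11-bis(TBS-oxy)-12-nordriman-8-ol
Conditions: TBSCl (1.05 equiv), imidazole, CH2Cl2, 0 °C
Reagents that add atoms: tert-butyldimethylsilyl chloride, CC(C)(C)[Si](C)(C)Cl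
Why: Rate-controlled silylation, since primary C11–OH reacts far faster with TBSCl than axial C8–OH, which is syn-axial to the C10 methyl.

Step 15
Reactants: 25 8-alcohol
Product: 26 (3R,5S,9R,10R)-3,11-bis(TBS-oxy)-12-nordriman-8-one
Conditions: Dess–Martin periodinane, CH2Cl2, 0 °C → rt
Reagents that add atoms: none
Why: Dess–Martin oxidation under near-neutral conditions erases the temporary C8 stereocentre without β-elimination of the silyloxy group, and C9 keeps its equatorial, thermodynamically preferred side chain.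

Step 16
Reactants: 26 8-ketone
Product: 29 (3R,5S,9R,10R)-3,11-bis(TBS-oxy)-12-nordrim-6-en-8-one, via lithium enolate 27 (not isolated), via trimethylsilyl enol ether 28 (not isolated)
Conditions: LiN(iPr)2, THF, −78 °C; Me3SiCl, −78 → 0 °C; then Pd(OAc)2 (1.05 equiv), MeCN, rt
Reagents that add atoms: none
Why: Saegusa–Ito dehydrogenation, in which the amide base removes a C7 proton kinetically (C9–H is tertiary and flanked by C10), divalent palladium binds C7 of the silyl enol ether, and β-hydride loss from C6 gives the C6=C7 enone.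

Step 17
Reactants: 29 6-en-8-one
Product: 30 (3R,5S,9R,10R)-3,11-bis(TBS-oxy)drima-6,8(12)-diene
Conditions: Cp2TiMe2 (3 equiv), toluene, 70 °C, dark
Reagents that add atoms: dimethyltitanocene Cp2TiMe2, C[Ti+2]C.c1cc[cH-]c1.c1cc[cH-]c1
Why: Petasis methylenation, in which Cp2Ti=CH2 formed on heating undergoes [2+2] addition and cycloreversion at the C8 carbonyl and, being non-basic, neither epimerises C9 nor expels the β-silyloxy group.

Step 18
Reactants: 30 bis-silyl diene
Product: 31 (3R,5S,9R,10R)-drima-6,8(12)-diene-3,11-diol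
Conditions: Bu4NF (excess), THF, 50 °C
Reagents that add atoms: none
Why: Fluoride-mediated desilylation removes both silyl ethers under non-acidic conditions that should not isomerise the exocyclic diene.

Step 19
Reactants: 31 diene diol; 32 umbelliferone (7-hydroxy-2H-chromen-2-one)
Product: 33 target CNP0259618.4
Conditions: PPh3 (1.1 equiv), DIAD (1.1 equiv), THF, 0 °C → rt
Reagents that add atoms: none
Why: Mitsunobu etherification, in which the acidic phenol displaces the oxyphosphonium of primary C11–OH by SN2 without touching a stereocentre, while the C3–OH next to quaternary C4 is too hindered to compete at about one equivalent of reagents.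

## Compound list

| No. | Name | SMILES | Role |
|---|---|---|---|
| 1 | hex-4-yn-1-ol | CC#CCCCO | starting material |
| 2 | hex-4-ynal | CC#CCCC=O | intermediate |
| 3 | 3-methylbut-3-enoic acid | C=C(C)CC(=O)O | starting material |
| 4 | (S)-4-benzyl-1,3-oxazolidin-2-one | O=C1N[C@@H](Cc2ccccc2)CO1 | starting material |
| 5 | 3-methylbut-3-enoic pivalic anhydride | C=C(C)CC(=O)OC(=O)C(C)(C)C | intermediate |
| 6 | (S)-4-benzyl-3-(3-methylbut-3-enoyl)-1,3-oxazolidin-2-one | C=C(C)CC(=O)N1[C@@H](Cc2ccccc2)COC1=O | intermediate |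
| 7 | (Z)-dibutylboron dienolate of 6 | C=C(C)/C=C(\OB(CCCC)CCCC)N1[C@@H](Cc2ccccc2)COC1=O | intermediate |
| 8 | O8-dibutylboron aldolate of 9 | C=C(C)[C@H](C(=O)N1[C@@H](Cc2ccccc2)COC1=O)[C@H](OB(CCCC)CCCC)CCC#CC | intermediate |
| 9 | (S)-4-benzyl-3-[(2S,3R)-3-hydroxy-2-(prop-1-en-2-yl)oct-6-ynoyl]-1,3-oxazolidin-2-one (syn aldol) | C=C(C)[C@H](C(=O)N1[C@@H](Cc2ccccc2)COC1=O)[C@H](O)CCC#CC | intermediate |
| 10 | (2R,3R)-2-(prop-1-en-2-yl)oct-6-yne-1,3-diol | C=C(C)[C@H](CO)[C@H](O)CCC#CC | intermediate |
| 11 | (4R,5R)-2,2-dimethyl-4-(pent-3-yn-1-yl)-5-(prop-1-en-2-yl)-1,3-dioxane (4,5-cis) | C=C(C)[C@@H]1COC(C)(C)O[C@@H]1CCC#CC | intermediate |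
| 12 | Co2(CO)6 complex of 11, dicobalt unit bridging C4≡C5 | C=C(C)[C@@H]1COC(C)(C)O[C@@H]1CCC23[Co-3]4(C#[O+])(C#[O+])(C#[O+])[Co-3]2(C#[O+])(C#[O+])(C#[O+])C34C | intermediate |
| 13 | (8R,9R,10S) ring A-nor enone: 2-methylcyclopent-2-enone (C3=O, C4-CH3, C4=C5, C10, C1H2) fused at C5-C10 to ring B; C10-CH3, C11 and O8 on one face; O8/O11 acetonide | O=C1C[C@@]2(C)[C@@H]3COC(C)(C)O[C@@H]3CCC2=C1C | intermediate |
| 14 | lithium cross-conjugated dienolate of 13 (C1=C3-O, C4=C5) | [Li+].[O-]C1=C[C@@]2(C)[C@@H]3COC(C)(C)O[C@@H]3CCC2=C1C | intermediate |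
| 15 | (8R,9R,10R) silyl dienol ether: C1=C3(OSiMe3)-C4(CH3)=C5 cyclopentadiene on quaternary C10, otherwise as 13 (key-step precursor) | C[Si](C)(C)OC1=C[C@@]2(C)[C@@H]3COC(C)(C)O[C@@H]3CCC2=C1C | intermediate |
| 16 | silyloxycyclopropane: C2H2 bridging C1 and C3 of 15 on the face of the C10 methyl; C4=C5 retained | C[Si](C)(C)O[C@@]12C[C@@H]1[C@@]3(C)[C@@H]4COC(C)(C)O[C@@H]4CCC3=C2C | intermediate |
| 17 | 1-chloro-4-methyl-4-en-3-one with six-membered ring A; Cl on C1 drawn anti to the C10 methyl (either C1 epimer eliminates) | O=C1C[C@@H](Cl)[C@@]2(C)[C@@H]3COC(C)(C)O[C@@H]3CCC2=C1C | intermediate |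
| 18 | (8R,9R,10S) 4-methyl-1,4-dien-3-one with ring B, O8/O11 acetonide (key-step product) | O=C1C=C[C@@]2(C)[C@@H]3COC(C)(C)O[C@@H]3CCC2=C1C | intermediate |
| 19 | (8R,9R,10S) 4-methyl-4-en-3-one, O8/O11 acetonide | O=C1CC[C@@]2(C)[C@@H]3COC(C)(C)O[C@@H]3CCC2=C1C | intermediate |
| 20 | lithium C3-C4 enolate, trans-fused (5S,8R,9R,10R) | [Li+].[O-]C=1CC[C@@]2(C)[C@@H]3COC(C)(C)O[C@@H]3CC[C@@H]2C=1C | intermediate |
| 21 | (5S,8R,9R,10R)-8,11-(isopropylidenedioxy)-12-nordriman-3-one | O=C1CC[C@@]2(C)[C@@H]3COC(C)(C)O[C@@H]3CC[C@@H]2C1(C)C | intermediate |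
| 22 | (3R,5S,8R,9R,10R)-8,11-(isopropylidenedioxy)-12-nordriman-3-ol (equatorial OH) | O[C@@H]1CC[C@@]2(C)[C@@H]3COC(C)(C)O[C@@H]3CC[C@@H]2C1(C)C | intermediate |
| 23 | 3-O-TBS ether of 22 | CC(C)(C)[Si](C)(C)O[C@@H]1CC[C@@]2(C)[C@@H]3COC(C)(C)O[C@@H]3CC[C@@H]2C1(C)C | intermediate |
| 24 | (3R,5S,8R,9R,10R)-3-(TBS-oxy)-12-nordrimane-8,11-diol | CC(C)(C)[Si](C)(C)O[C@@H]1CC[C@@]2(C)[C@H](CO)[C@H](O)CC[C@@H]2C1(C)C | intermediate |
| 25 | (3R,5S,8R,9R,10R)-3,11-bis(TBS-oxy)-12-nordriman-8-ol | CC(C)(C)[Si](C)(C)O[C@@H]1CC[C@@]2(C)[C@H](CO[Si](C)(C)C(C)(C)C)[C@H](O)CC[C@@H]2C1(C)C | intermediate |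
| 26 | (3R,5S,9R,10R)-3,11-bis(TBS-oxy)-12-nordriman-8-one | CC(C)(C)[Si](C)(C)O[C@@H]1CC[C@@]2(C)[C@H](CO[Si](C)(C)C(C)(C)C)C(=O)CC[C@@H]2C1(C)C | intermediate |
| 27 | lithium C7-C8 enolate of 26 | CC(C)(C)[Si](C)(C)O[C@@H]1CC[C@@]2(C)[C@H](CO[Si](C)(C)C(C)(C)C)C([O-])=CC[C@@H]2C1(C)C.[Li+] | intermediate |
| 28 | 8-trimethylsilyloxy-7-ene (silyl enol ether of 26) | CC(C)(C)[Si](C)(C)O[C@@H]1CC[C@@]2(C)[C@H](CO[Si](C)(C)C(C)(C)C)C(O[Si](C)(C)C)=CC[C@@H]2C1(C)C | intermediate |
| 29 | (3R,5S,9R,10R)-3,11-bis(TBS-oxy)-12-nordrim-6-en-8-one | CC(C)(C)[Si](C)(C)O[C@@H]1CC[C@@]2(C)[C@H](CO[Si](C)(C)C(C)(C)C)C(=O)C=C[C@@H]2C1(C)C | intermediate |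
| 30 | (3R,5S,9R,10R)-3,11-bis(TBS-oxy)drima-6,8(12)-diene | CC(C)(C)[Si](C)(C)O[C@@H]1CC[C@@]2(C)[C@H](CO[Si](C)(C)C(C)(C)C)C(=C)C=C[C@@H]2C1(C)C | intermediate |
| 31 | (3R,5S,9R,10R)-drima-6,8(12)-diene-3,11-diol | O[C@@H]1CC[C@@]2(C)[C@H](CO)C(=C)C=C[C@@H]2C1(C)C | intermediate |
| 32 | umbelliferone (7-hydroxy-2H-chromen-2-one) | O=c1ccc2ccc(O)cc2o1 | starting material |
| 33 | 7-{[(3R,5S,9R,10R)-3-hydroxydrima-6,8(12)-dien-11-yl]oxy}-2H-chromen-2-one (CNP0259618.4) | C=C1C=C[C@@H]2C(C)(C)[C@H](O)CC[C@@]2(C)[C@@H]1COc1ccc2ccc(=O)oc2c1 | target |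

## Step count

Total step count: 19.
Longest linear sequence: 18 (steps 2–19; step 1 is a one-step branch).

## Steps most likely to fail

**1. Step 8 (ring enlargement).**
- The trimethylsilyl group may be lost to zinc iodide before methylene transfer.
- A second methylene transfer may occur at C4=C5.
- An outer cyclopropane bond may break instead of C1–C3 in the iron stage.
- The acetonide may open under Lewis acid.

Fallback, from 15 back to the route at 19: a dihalocarbene ring enlargement, which needs neither a one-electron oxidant nor a Lewis acid. Dichlorocarbene (Cl3CCO2Na, DME, reflux) adds to C1=C3 and gives the 2,2-dichloro silyloxycyclopropane F1. On continued heating one C–Cl bond ionises with disrotatory opening of C1–C3 (cyclopropyl to allyl cation). Loss of the silyl group then gives the 2-chloro-4-methyl-1,4-dien-3-one F2. Treatment with H2, Pd/C and Et3N in EtOAc saturates C1=C2 and hydrogenolyses C2–Cl, which gives 19.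

**2. Step 6 (Pauson–Khand).**
- Insertion of the 1,1-disubstituted alkene into the cobalt–carbon bond may be slow, with decomplexation on prolonged heating.
- Facial selectivity at C10 may erode, because the favoured chair develops a syn-axial contact between O8 and the C10 methyl.

Fallback, from 11 back to the route at 13: ring closure and carbonylation are separated. Cp2ZrCl2 with n-BuLi (2 equiv) in THF, −78 °C → rt, couples alkyne and alkene reductively to the zirconatricycle F3. Its formation is reversible, so C10 is selected under thermodynamic rather than kinetic control. CO (1 atm, 0 °C → rt) then inserts into the C1–Zr bond, and reductive elimination closes C3–C4 to give 13.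

**3. Step 19 (Mitsunobu).**
- Displacement at the β-branched C11 may be sluggish.
- The oxyphosphonium may eliminate across C9–C11 towards a cross-conjugated triene.
- C3–OH may be activated in competition.

Fallback, from 31 back to the route at 33: activation and displacement are separated. MsCl (1.0 equiv) with 2,4,6-collidine in CH2Cl2 at −20 °C gives the primary C11 mesylate F4, so the chemoselectivity is settled before the coumarin is brought in. Then 32 with Cs2CO3 in DMF at 50 °C forms the ether by Williamson displacement with the free caesium phenoxide.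

## Further compounds

F1 | step 8 | 2,2-dichloro silyloxycyclopropane (CCl2 bridging C1 and C3 of 15 on the face of the C10 methyl) | C[Si](C)(C)O[C@@]12C(Cl)(Cl)[C@@H]1[C@@]3(C)[C@@H]4COC(C)(C)O[C@@H]4CCC3=C2C
F2 | step 8 | (8R,9R,10R) 2-chloro-4-methyl-1,4-dien-3-one, O8/O11 acetonide | O=C1C(Cl)=C[C@@]2(C)[C@@H]3COC(C)(C)O[C@@H]3CCC2=C1C
F3 | step 6 | zirconatricycle: Cp2Zr bonded to C1 and C4, C4=C5, C5-C10 closed, otherwise as 13 | [Zr+2]1C[C@@]2(C)[C@@H]3COC(C)(C)O[C@@H]3CCC2=C1C.c1cc[cH-]c1.c1cc[cH-]c1
F4 | step 19 | (3R,5S,9R,10R)-3-hydroxydrima-6,8(12)-dien-11-yl methanesulfonate | O[C@@H]1CC[C@@]2(C)[C@H](COS(C)(=O)=O)C(=C)C=C[C@@H]2C1(C)C
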